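**Retrosynthetic overview**
1. The last and key cut is the ester O–CH2 bond. It gives heptatriacontanoic acid (C37) and a 4-hydroxyphenethyl cation equivalent, the dearomatised spiro[2.5]octa-4,7-dien-6-one, made in the flask from 4-(2-bromoethyl)phenol.
2. The C37 acid is cut at C15–C16 into a docosyl (C22) Grignard reagent and 15-bromopentadecanoic acid (C15).
3. 15-Bromopentadecanoic acid comes from the bulk fragrance lactone ω-pentadecalactone by opening with HBr.
4. Rings: the arene is bought and the macrolactone is opened in step 1. The only ring made is the transient spiro-cyclopropane, closed and reopened within step 3.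

Assumption: the SMILES has no stereocentre, so the target is achiral and nothing needs to be set; the acyl chain is read as 37 carbons including C=O (heptatriacontanoyl, C45H82O3).

**Step 1**
Reactants: 1 ω-pentadecalactone (oxacyclohexadecan-2-one)
Product: 2 15-bromopentadecanoic acid
Conditions: 33% HBr/AcOH, cat. H2SO4, 100 °C, 16 h
Reagents that add atoms: hydrogen bromide, Br
Why: Acidolytic lactone opening, in which bromide displaces the protonated oxygen at the primary ω-carbon (SN2 alkyl–oxygen cleavage), is the standard way from macrolactones to ω-bromo acids, and no other functional group is present.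

**Step 2**
Reactants: 2 15-bromopentadecanoic acid; 3 1-bromodocosane
Product: 6 heptatriacontanoic acid, via docosylmagnesium bromide 4 (not isolated), via chloromagnesium 15-bromopentadecanoate 5 (not isolated)
Conditions: 3 (1.5 equiv), Mg, THF, 50 °C; 2, MeMgCl (0.95 equiv), THF, −20 °C; combine, Li2CuCl4 (5 mol %), NMP, −20 °C → rt; 2 M HCl
Reagents that add atoms: none
Why: This is a Kochi-type copper-catalysed sp3–sp3 Grignard cross-coupling on the halomagnesium salt of an ω-bromo acid, where the carboxylate is inert to RMgX at or below room temperature and the primary bromide couples, joining C22 + C15 = C37.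

**Step 3**
Reactants: 6 heptatriacontanoic acid; 7 4-(2-bromoethyl)phenol
Product: 9 2-(4-hydroxyphenyl)ethyl heptatriacontanoate, via spiro[2.5]octa-4,7-dien-6-one 8 (not isolated)
Conditions: 7 (1.3 equiv), KOtBu (1.25 equiv), THF (0.02 M), −20 → 0 °C, 30 min; cannula-filter dropwise into 6 (1.0 equiv), i-Pr2NEt (10 mol %), PhMe, 65 °C; aq NH4Cl
Reagents that add atoms: none
Why: Proposed new method: one equivalent of base turns 7 into its phenoxide, which closes by Ar1⁻-3 participation to the dearomatised spirocyclopropane 8 with the phenol oxygen masked as a dienone C=O; in the acid-buffered second stage the soluble ammonium carboxylate of 6 attacks a cyclopropane CH2 (homo-1,6-addition) while a second molecule of 6 protonates the emerging phenoxide and regenerates carboxylate, so strain release plus rearomatisation drives O–CH2 bond formation, no acylating agent or free phenoxide is present and aryl ester formation is impossible; the closest known reaction types are solvolytic opening of Winstein-type spirodienones (phenonium chemistry), duocarmycin-type cyclopropane alkylation and amine-catalysed acid–epoxide ring opening, none of them used as a 1:1 preparative esterification of a free fatty acid.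

**Compound list**
1 | ω-pentadecalactone (oxacyclohexadecan-2-one) | O=C1CCCCCCCCCCCCCCO1 | starting material
2 | 15-bromopentadecanoic acid | OC(=O)CCCCCCCCCCCCCCBr | intermediate
3 | 1-bromodocosane | CCCCCCCCCCCCCCCCCCCCCCBr | starting material
4 | docosylmagnesium bromide | CCCCCCCCCCCCCCCCCCCCCC[Mg]Br | intermediate
5 | chloromagnesium 15-bromopentadecanoate | BrCCCCCCCCCCCCCCC(=O)O[Mg]Cl | intermediate
6 | heptatriacontanoic acid | CCCCCCCCCCCCCCCCCCCCCCCCCCCCCCCCCCCCC(=O)O | intermediate
7 | 4-(2-bromoethyl)phenol | Oc1ccc(CCBr)cc1 | starting material
8 | spiro[2.5]octa-4,7-dien-6-one | O=C1C=CC2(CC2)C=C1 | intermediate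
9 | 2-(4-hydroxyphenyl)ethyl heptatriacontanoate | CCCCCCCCCCCCCCCCCCCCCCCCCCCCCCCCCCCCC(=O)OCCc1ccc(O)cc1 | target

**Total step count:** 3
**Longest linear sequence:** 3 (1 → 2 → 6 → 9)

**Steps most likely to fail**

Step 3 (proposed new step).
- Risks: the phenoxide of 7 can attack 8 and give aryl ether oligomers, which is why the step uses high dilution and an excess of 7. Opening of 8 may be slow at the low concentration that the waxy acid 6 allows.
- Fallback (known chemistry): it sets out from 6 and comes back at 9.
- 6 is heated with tyrosol (2-(4-hydroxyphenyl)ethanol, OCCc1ccc(O)cc1, 3 equiv) and TsOH·H2O (5 mol %) in toluene under Dean–Stark reflux.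
- This is a Fischer esterification, so only the aliphatic OH reacts and the phenol stays free. Excess tyrosol is washed out with water.
- This fallback makes no new compound (F0).

Step 2.
- Risks: Wurtz homocoupling of 4, poor solubility of 4 and 5 in cold THF, and difficult separation of waxy hydrocarbons from 6.
- Fallback: it sets out from 2 and comes back at 6.
- 2 is esterified (MeOH, cat. H2SO4, reflux) to methyl 15-bromopentadecanoate F1.
- Commercial 1-docosene is hydroborated with 9-BBN in THF to B-docosyl-9-borabicyclo[3.3.1]nonane F2.
- An alkyl–alkyl Suzuki coupling (Pd(OAc)2/PCy3, K3PO4·H2O, THF, rt) joins them to methyl heptatriacontanoate F3, which can be purified by chromatography.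
- LiOH in THF/H2O at 60 °C, then HCl, gives 6.

Step 1.
- Risks: incomplete conversion, or contamination with acetoxy acid or oligoester.
- Fallback: it sets out from 1 and comes back at 2. It separates the ring opening from the C–Br formation.
- 1 is saponified (KOH, aq MeOH, reflux, then HCl) by acyl–oxygen cleavage to crystalline 15-hydroxypentadecanoic acid F4.
- The free primary alcohol of F4 is then converted with 48% aq HBr/H2SO4 at reflux to 2.

**Further compounds**
F0 | step 3 | none | none
F1 | step 2 | methyl 15-bromopentadecanoate | COC(=O)CCCCCCCCCCCCCCBr
F2 | step 2 | B-docosyl-9-borabicyclo[3.3.1]nonane | CCCCCCCCCCCCCCCCCCCCCCB1C2CCCC1CCC2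
F3 | step 2 | methyl heptatriacontanoate | CCCCCCCCCCCCCCCCCCCCCCCCCCCCCCCCCCCCC(=O)OC
F4 | step 1 | 15-hydroxypentadecanoic acid | OC(=O)CCCCCCCCCCCCCCO
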